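C1 is the quaternary ring carbon bearing the hydroxyl and the undecanoyl group, C2 and C5 carry the acetates, and C3=C4 is the ring alkene.
Enabling feature: C2, C1 and C5 of the cyclopentene form a triol triad with a mirror plane through C1 and the midpoint of C3=C4, so the C2–C3 and C5–C4 bonds are equivalent and cutting both leaves a symmetric 2,2-disubstituted malonaldehyde.
Retrosynthesis: unmask the C1 hydroxyl from a PMB ether and the ketone from an alkyne; cut C3=C4 (metathesis); cut C2–C3 and C5–C4 together (two vinyl nucleophiles on the dialdehyde); cut the C1–alkyne bond (1-undecyne plus 2,2-dimethyl-1,3-dioxan-5-one).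
Forward: the side chain is attached to C1 first, both vinyl arms are installed in one two-directional Grignard step, the single ring (the cyclopentene) is closed by metathesis, and alkyne hydration and PMB removal complete the route.
Stereochemistry: C2 and C5, and with them the pseudoasymmetric C1, arise from five-membered magnesium chelates between each formyl oxygen and the C1 ether oxygen, with vinyl entering past the slim alkyne; the target is meso, so no absolute control is required.

Key step: step 5

Remark: the target and all symmetric intermediates are meso; desymmetrised in-flask and fallback compounds are racemic and are drawn as one enantiomer. "Threo" means that the carbinol oxygen and the C1 ether oxygen lie on opposite sides in the Fischer projection of the C3–C2–C1–C5 chain, which becomes trans on the ring.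

Step 1
Reactants: 1 1-undecyne; 2 2,2-dimethyl-1,3-dioxan-5-one
Product: 4 2,2-dimethyl-5-(undec-1-ynyl)-1,3-dioxan-5-ol, via 1-undecynyllithium 3 (not isolated)
Conditions: n-BuLi, THF, −78 °C; then 2, −78 to 0 °C; aq NH4Cl
Reagents that add atoms: none
Why: 1,2-addition of a lithium acetylide to a ketone; the weakly basic acetylide should add to the unhindered dioxanone carbonyl faster than it enolises it at −78 °C, and no stereocentre is formed.

Step 2
Reactants: 4 2,2-dimethyl-5-(undec-1-ynyl)-1,3-dioxan-5-ol
Product: 6 5-(4-methoxybenzyloxy)-2,2-dimethyl-5-(undec-1-ynyl)-1,3-dioxane, via sodium alkoxide 5 (not isolated)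
Conditions: NaH, DMF, 0 °C; then 4-methoxybenzyl chloride, Bu4NI (cat.), 0 °C to rt
Reagents that add atoms: 4-methoxybenzyl chloride, COc1ccc(CCl)cc1
Why: Williamson etherification; the tertiary propargylic alkoxide is nucleophilic and unencumbered on its alkyne side, and iodide catalysis supplies the more reactive benzylic iodide.

Step 3
Reactants: 6 5-(4-methoxybenzyloxy)-2,2-dimethyl-5-(undec-1-ynyl)-1,3-dioxane
Product: 7 2-(4-methoxybenzyloxy)-2-(undec-1-ynyl)propane-1,3-diol
Conditions: AcOH/H2O/THF (3:1:1), 40 °C
Reagents that add atoms: none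
Why: Acid-catalysed hydrolysis of an isopropylidene acetal; the PMB ether and the internal alkyne should be inert to warm aqueous acetic acid.

Step 4
Reactants: 7 2-(4-methoxybenzyloxy)-2-(undec-1-ynyl)propane-1,3-diol
Product: 8 2-(4-methoxybenzyloxy)-2-(undec-1-ynyl)propanedial
Conditions: Dess–Martin periodinane (2.5 equiv), CH2Cl2, 0 °C to rt; short silica pad (Et2O/pentane); used at once
Reagents that add atoms: none
Why: Dess–Martin oxidation of both primary alcohols; the dialdehyde has no α-hydrogen, and the non-basic, non-aqueous procedure should limit hydrate formation and deformylation.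

Step 5
Reactants: 8 2-(4-methoxybenzyloxy)-2-(undec-1-ynyl)propanedial; 9 vinylmagnesium bromide (two equivalents, one per formyl group)
Product: 11 meso threo,threo-4-(4-methoxybenzyloxy)-4-(undec-1-ynyl)hepta-1,6-diene-3,5-diol, via bromomagnesium alkoxide mono-adduct 10 (not isolated)
Conditions: MgBr2·OEt2 (2.5 equiv), CH2Cl2, −78 °C; then CH2=CHMgBr (1.0 M in THF, 2.6 equiv), −78 to −40 °C; aq NH4Cl
Reagents that add atoms: vinylmagnesium bromide (second equivalent of 9), C=C[Mg]Br
Why: Two successive Cram-chelate Grignard additions: magnesium binds a formyl oxygen together with the C1 ether oxygen in a five-membered chelate and the first equivalent of 9 delivers vinyl to that carbonyl carbon to give mono-adduct 10, after which the second equivalent adds in the same way to the remaining formyl group to give the bis-alkoxide. The closest known reaction type is the chelation-controlled addition of vinylmagnesium halides to α-benzyloxy aldehydes, used here at both ends of one malonaldehyde. No ring closes; the step forms the C2–C3 and C5–C4 bonds and both secondary carbinols. The C2 and C5 configurations are set by the chelate ring, which holds the alkynyl rod and the other one-carbon arm on opposite faces so that vinyl enters past the alkyne, and C1 becomes a pseudoasymmetric centre because two like additions occur on mirror-related arms. The step needs the chelate face at both aldehydes, and the coordinating PMB ether, pre-complexation with MgBr2·OEt2 in CH2Cl2 and the small effective size of the alkyne compared with a magnesium-bound formyl or alkoxide-bearing arm should secure it.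

Step 6
Reactants: 11 meso threo,threo-4-(4-methoxybenzyloxy)-4-(undec-1-ynyl)hepta-1,6-diene-3,5-diol
Product: 12 meso 4-(4-methoxybenzyloxy)-4-(undec-1-ynyl)hepta-1,6-diene-3,5-diyl diacetate
Conditions: Ac2O (3 equiv), DMAP (cat.), pyridine, CH2Cl2, rt
Reagents that add atoms: acetic anhydride, CC(=O)OC(C)=O
Why: DMAP-catalysed acylation of two secondary allylic alcohols; the C–O bonds are not touched, so the configuration is retained.

Step 7
Reactants: 12 meso 4-(4-methoxybenzyloxy)-4-(undec-1-ynyl)hepta-1,6-diene-3,5-diyl diacetate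
Product: 13 meso 2-(4-methoxybenzyloxy)-2-(undec-1-ynyl)cyclopent-4-ene-1,3-diyl diacetate
Conditions: second-generation Grubbs catalyst (H2IMes)(PCy3)Cl2Ru=CHPh (5 mol %), CH2Cl2 (0.01 M), 40 °C
Reagents that add atoms: none
Why: Ring-closing metathesis of a 1,6-diene to a cyclopentene with loss of ethylene; the hindered internal alkyne could take part only through a cyclobutene-forming enyne closure, which should not compete.

Step 8
Reactants: 13 meso 2-(4-methoxybenzyloxy)-2-(undec-1-ynyl)cyclopent-4-ene-1,3-diyl diacetate
Product: 14 meso 2-(4-methoxybenzyloxy)-2-undecanoylcyclopent-4-ene-1,3-diyl diacetate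
Conditions: Ph3PAuNTf2 (5 mol %), H2O (5 equiv), 1,4-dioxane, rt
Reagents that add atoms: water, O
Why: Neighbouring-ester-assisted gold-catalysed alkyne hydration: an acetate carbonyl cis to the alkyne should add 6-exo-dig to the gold-bound triple bond at the carbon attached to C1, and water then opens the cyclic acyloxonium so that the ketone sits at that carbon and the acetyl group returns to its oxygen; the ring alkene cannot reach the alkyne and C1 has no hydrogen to epimerise.

Step 9
Reactants: 14 meso 2-(4-methoxybenzyloxy)-2-undecanoylcyclopent-4-ene-1,3-diyl diacetate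
Product: 15 meso 2-hydroxy-2-undecanoylcyclopent-4-ene-1,3-diyl diacetate
Conditions: DDQ (1.5 equiv), CH2Cl2/pH 7 phosphate buffer (10:1), 0 °C to rt
Reagents that add atoms: none
Why: DDQ oxidative cleavage of a p-methoxybenzyl ether under neutral buffered conditions, which should spare the allylic acetates, the alkene and the tertiary α-ketol; the C1 hydroxyl is trans to both acetates, so acyl migration is not expected.

**Compound list**
1 | 1-undecyne | CCCCCCCCCC#C | starting material
2 | 2,2-dimethyl-1,3-dioxan-5-one | CC1(C)OCC(=O)CO1 | starting material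
3 | 1-undecynyllithium (not isolated) | CCCCCCCCCC#C[Li] | intermediate
4 | 2,2-dimethyl-5-(undec-1-ynyl)-1,3-dioxan-5-ol | CCCCCCCCCC#CC1(O)COC(C)(C)OC1 | intermediate
5 | sodium 2,2-dimethyl-5-(undec-1-ynyl)-1,3-dioxan-5-olate (not isolated) | CCCCCCCCCC#CC1([O-])COC(C)(C)OC1.[Na+] | intermediate
6 | 5-(4-methoxybenzyloxy)-2,2-dimethyl-5-(undec-1-ynyl)-1,3-dioxane | CCCCCCCCCC#CC1(OCc2ccc(OC)cc2)COC(C)(C)OC1 | intermediate
7 | 2-(4-methoxybenzyloxy)-2-(undec-1-ynyl)propane-1,3-diol | CCCCCCCCCC#CC(OCc1ccc(OC)cc1)(CO)CO | intermediate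
8 | 2-(4-methoxybenzyloxy)-2-(undec-1-ynyl)propanedial (achiral malonaldehyde) | CCCCCCCCCC#CC(OCc1ccc(OC)cc1)(C=O)C=O | intermediate
9 | vinylmagnesium bromide | C=C[Mg]Br | starting material
10 | bromomagnesium alkoxide of threo-3-hydroxy-2-(4-methoxybenzyloxy)-2-(undec-1-ynyl)pent-4-enal (racemic, not isolated) | CCCCCCCCCC#C[C@@](OCc1ccc(OC)cc1)([C@@H](O[Mg]Br)C=C)C=O | intermediate
11 | meso threo,threo-4-(4-methoxybenzyloxy)-4-(undec-1-ynyl)hepta-1,6-diene-3,5-diol | CCCCCCCCCC#C[C@@](OCc1ccc(OC)cc1)([C@@H](O)C=C)[C@H](O)C=C | intermediate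
12 | meso 4-(4-methoxybenzyloxy)-4-(undec-1-ynyl)hepta-1,6-diene-3,5-diyl diacetate | CCCCCCCCCC#C[C@@](OCc1ccc(OC)cc1)([C@@H](OC(C)=O)C=C)[C@H](OC(C)=O)C=C | intermediate
13 | meso 2-(4-methoxybenzyloxy)-2-(undec-1-ynyl)cyclopent-4-ene-1,3-diyl diacetate (acetates cis to each other and to the alkyne, trans to the ether oxygen) | CCCCCCCCCC#C[C@@]1(OCc2ccc(OC)cc2)[C@@H](OC(C)=O)C=C[C@H]1OC(C)=O | intermediate
14 | meso 2-(4-methoxybenzyloxy)-2-undecanoylcyclopent-4-ene-1,3-diyl diacetate (same relative configuration) | CCCCCCCCCCC(=O)[C@@]1(OCc2ccc(OC)cc2)[C@@H](OC(C)=O)C=C[C@H]1OC(C)=O | intermediate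
15 | meso 2-hydroxy-2-undecanoylcyclopent-4-ene-1,3-diyl diacetate (acetates cis to each other and to the acyl group, trans to the hydroxyl) | CCCCCCCCCCC(=O)[C@@]1(O)[C@@H](OC(C)=O)C=C[C@H]1OC(C)=O | target

**Totals**
Total steps: 9. Longest linear sequence: 9 (fully linear from 1-undecyne).

**Steps most likely to fail**

1. Step 5. Facial selectivity may be low or reversed at one or both formyl groups. A six-membered magnesium chelate across the two carbonyl oxygens (first addition), across the new alkoxide and the remaining carbonyl (second addition), or an open transition state would bring vinyl in from the other carbonyl face. Fallback: accept open-transition-state control and correct the carbinol configuration after ring closure. It sets out from 8. Vinyllithium in THF at −78 °C without a chelating Lewis acid should favour, by a Felkin–Anh arrangement with the ether oxygen anti to the nucleophile and the alkyne as the small group, meso erythro,erythro-4-(4-methoxybenzyloxy)-4-(undec-1-ynyl)hepta-1,6-diene-3,5-diol F1. Ring-closing metathesis with the second-generation Grubbs catalyst (H2IMes)(PCy3)Cl2Ru=CHPh in CH2Cl2 should give meso 2-(4-methoxybenzyloxy)-2-(undec-1-ynyl)cyclopent-4-ene-1,3-diol F2, in which both hydroxyls are cis to the ether oxygen. Double Mitsunobu esterification (AcOH, PPh3, DIAD, THF) should invert both allylic carbinols, the acetate entering from the alkyne-flanked face, and the sequence comes back to the route at 13.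

2. Step 8. Regiocontrol may be lost: water can add at the distal alkyne carbon, the position favoured by the propargylic oxygen, or a 1,5-hydride shift from the PMB methylene to the gold-activated alkyne may compete with acetate participation. Fallback: a silicon tether that fixes oxygen on the proximal alkyne carbon by ring size, followed by Tamao–Fleming oxidation. It sets out from 13. Methanolysis (K2CO3, MeOH, 0 °C) should give meso 2-(4-methoxybenzyloxy)-2-(undec-1-ynyl)cyclopent-4-ene-1,3-diol F3, in which both hydroxyls are trans to the ether oxygen. Silylation with (HMe2Si)2NH (neat, 60 °C) should give the bis(dimethylsilyl) ether F4. Pt2[(CH2=CHSiMe2)2O]3 (zerovalent platinum, THF, rt) should effect 5-exo-dig syn hydrosilylation by one Si–H group to give the bicyclic alkenylsiloxane F5. Oxidation (H2O2, KF, KHCO3, THF/MeOH) should give meso 2-(4-methoxybenzyloxy)-2-undecanoylcyclopent-4-ene-1,3-diol F6. Acetylation (Ac2O, DMAP, pyridine) comes back to the route at 14.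

3. Step 4. The dialdehyde may be lost through hydration, oligomerisation or nucleophile-induced deformylation during oxidation and handling. Fallback: never form a 1,3-dialdehyde, and oxidise and vinylate one arm at a time. It sets out from 7. Monosilylation (NaH, 1 equiv, then TBSCl, THF) should give 3-(tert-butyldimethylsilyloxy)-2-(4-methoxybenzyloxy)-2-(undec-1-ynyl)propan-1-ol F7. Dess–Martin oxidation should give 3-(tert-butyldimethylsilyloxy)-2-(4-methoxybenzyloxy)-2-(undec-1-ynyl)propanal F8. Chelate-controlled addition (MgBr2·OEt2, CH2=CHMgBr, CH2Cl2, −78 °C), in which the non-coordinating silyl ether leaves only the five-membered chelate to the PMB oxygen, should give threo-1-(tert-butyldimethylsilyloxy)-2-(4-methoxybenzyloxy)-2-(undec-1-ynyl)pent-4-en-3-ol F9. Desilylation (Bu4NF, THF) should give threo-2-(4-methoxybenzyloxy)-2-(undec-1-ynyl)pent-4-ene-1,3-diol F10. Primary-selective oxidation (TEMPO, PhI(OAc)2, CH2Cl2) should give threo-3-hydroxy-2-(4-methoxybenzyloxy)-2-(undec-1-ynyl)pent-4-enal F11. A second chelate-controlled addition (MgBr2·OEt2, CH2=CHMgBr, 2.5 equiv) comes back to the route at 11.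

Further compounds
F1 | step 5 | meso erythro,erythro-4-(4-methoxybenzyloxy)-4-(undec-1-ynyl)hepta-1,6-diene-3,5-diol | CCCCCCCCCC#C[C@](OCc1ccc(OC)cc1)([C@@H](O)C=C)[C@H](O)C=C
F2 | step 5 | meso 2-(4-methoxybenzyloxy)-2-(undec-1-ynyl)cyclopent-4-ene-1,3-diol, hydroxyls cis to the ether oxygen | CCCCCCCCCC#C[C@]1(OCc2ccc(OC)cc2)[C@@H](O)C=C[C@H]1O
F3 | step 8 | meso 2-(4-methoxybenzyloxy)-2-(undec-1-ynyl)cyclopent-4-ene-1,3-diol, hydroxyls trans to the ether oxygen | CCCCCCCCCC#C[C@@]1(OCc2ccc(OC)cc2)[C@@H](O)C=C[C@H]1O
F4 | step 8 | bis(dimethylsilyl) ether of F3 | CCCCCCCCCC#C[C@@]1(OCc2ccc(OC)cc2)[C@@H](O[SiH](C)C)C=C[C@H]1O[SiH](C)C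
F5 | step 8 | bicyclic alkenylsiloxane from 5-exo-dig syn hydrosilylation (racemic) | CCCCCCCCC/C=C1/[Si](C)(C)O[C@H]2C=C[C@@H](O[SiH](C)C)[C@@]12OCc1ccc(OC)cc1
F6 | step 8 | meso 2-(4-methoxybenzyloxy)-2-undecanoylcyclopent-4-ene-1,3-diol | CCCCCCCCCCC(=O)[C@@]1(OCc2ccc(OC)cc2)[C@@H](O)C=C[C@H]1O
F7 | step 4 | 3-(tert-butyldimethylsilyloxy)-2-(4-methoxybenzyloxy)-2-(undec-1-ynyl)propan-1-ol (racemic) | CCCCCCCCCC#C[C@@](OCc1ccc(OC)cc1)(CO)CO[Si](C)(C)C(C)(C)C
F8 | step 4 | 3-(tert-butyldimethylsilyloxy)-2-(4-methoxybenzyloxy)-2-(undec-1-ynyl)propanal (racemic) | CCCCCCCCCC#C[C@@](OCc1ccc(OC)cc1)(C=O)CO[Si](C)(C)C(C)(C)C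
F9 | step 4 | threo-1-(tert-butyldimethylsilyloxy)-2-(4-methoxybenzyloxy)-2-(undec-1-ynyl)pent-4-en-3-ol (racemic) | CCCCCCCCCC#C[C@@](OCc1ccc(OC)cc1)([C@@H](O)C=C)CO[Si](C)(C)C(C)(C)C
F10 | step 4 | threo-2-(4-methoxybenzyloxy)-2-(undec-1-ynyl)pent-4-ene-1,3-diol (racemic) | CCCCCCCCCC#C[C@@](OCc1ccc(OC)cc1)([C@@H](O)C=C)CO
F11 | step 4 | threo-3-hydroxy-2-(4-methoxybenzyloxy)-2-(undec-1-ynyl)pent-4-enal (racemic) | CCCCCCCCCC#C[C@@](OCc1ccc(OC)cc1)([C@@H](O)C=C)C=O
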